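All runs are simulated from invented constants, noise included.

The easy step came first: from the north run to the south-east run I doubled c(partner) and left c(starting material) alone, and target at 30 min went from 0.0219 M to 0.0274 M.

| setting | north | south | south-east | south-west | east |
|---|---|---|---|---|---|
| starting material | 0.0500 M | 0.0200 M | 0.0500 M | 0.150 M | 0.100 M |
| partner | 0.0750 M | 0.0450 M | 0.150 M | 0.0750 M | 0.220 M |
| time |  |  |  |  | 30 min |

| run | time / min | [target] / M |
|---|---|---|
| north run | 2.3 | 0.0014 |
| north run | 6.9 | 0.0069 |
| north run | 13 | 0.0134 |
| north run | 21 | 0.0197 |
| north run | 30 | 0.0219 |
| south run | 2.3 | 4 × 10⁻⁴ |
| south run | 6.9 | 0.0028 |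
| south run | 13 | 0.0054 |
| south run | 21 | 0.0069 |
| south run | 30 | 0.0078 |
| south-east run | 2.3 | 0.0026 |
| south-east run | 6.9 | 0.0089 |
| south-east run | 13 | 0.0175 |
| south-east run | 21 | 0.0242 |
| south-east run | 30 | 0.0274 |
| south-west run | 2.3 | 0.0030 |
| south-west run | 6.9 | 0.0147 |
| south-west run | 13 | 0.0292 |
| south-west run | 21 | 0.0431 |
| south-west run | 30 | 0.0525 |

(each reading ± 3 × 10⁻⁴ M)

* how the opening rate goes with [starting material] round the charge of the north run: the exponent of the rate at two percent of starting material gone to target (one fixed amount of target, the same in the runs compared)
* how the opening rate goes with [partner] round the charge of the north run: the exponent of the rate at two percent of starting material gone to target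
* target in the east run at 30 min, as a share of the starting material charged

- Overall: starting material + partner -> target.
- Constant volume, constant temperature.
- The analysis sees a species whether free or bound.
- An order is taken over about fifteen percent of the charge, up and down.

That pair gave me the partner pay-off, 0.323: the exponent of target at that late time in c(partner), with c(starting material) held fixed. The north and south-west runs, which share a c(partner), gave the matching exponent in c(starting material), 0.796. Carrying the north reading to the east charge with both exponents, I reckoned 53.8% of the starting material charged.

The forecast, which held that “partner nearly saturates”, gave opening orders of 0.5 in starting material and 0.45 in partner. For the east run it gave 48%, less than my figure.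

The simulation gave orders of 0.48 and 0.32, and 56.0% for the east run. So the forecast held on starting material, came out higher than the flask on partner, and fell 8 percentage points short on the east run, while my reckoning fell 2.2 points short.

    starting material → intermediate (0.1200 min⁻¹)
    intermediate + partner → target (9.000 M⁻¹ min⁻¹)
    intermediate → side product (0.2088 min⁻¹)
    2 partner ⇌ idle reagent dimer, settled at all times (41.80 M⁻¹)
    2 starting material ⇌ idle substrate dimer, settled at all times (13.70 M⁻¹)

The east run falls short of its full charge at 30 min mainly from the tying up of partner as idle reagent dimer: without that step the run gives 78.1% of target against 56.0%, which recovers half of what is missing. In my reckoning the pay-off of 0.323, read off the north and south-east runs, turned the east run's partner charge, 2.93 times the north charge, into a factor of 1.42 on target. Carried from the north run to the south run, the same two exponents give 0.00895 M against that run's reading of 0.0078 M.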